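**Plan**

Numbering and enabling feature: the carbocycle is C1=C10(Me)–C9(=O)–C8(O-acyl)–C7–C6(O)–C5=C4(Me)–C3–C2 and the lactone is C7–C11(=C13)–C12(=O)–O–C6. The chain C9(=O)–C8–C7–C11–C12(=O) is a 1,5-dicarbonyl that runs through both the ten-membered ring and the γ-lactone. This is the retron of an enol/alkene [2+2] cycloaddition followed by retro-aldol cleavage.
Retrosynthetic cuts, in order: the O8–acyl ester; C8–O8 (enol ether oxidation); C11=C13 (Mannich methylenation); then C7–C11 and C8–C9 with C9–C11 restored, which gives an eleven-membered β-keto lactone with a vinyl group on C6; then C12–O (acylketene), C9–C11 (Meldrum's acid), C6–C7 (vinyl addition) and C1=C10 (olefination).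
Forward order: a linear Z,Z chain is built from neryl acetate and closed to the eleven-membered macrolactone. One photochemical operation then closes the γ-lactone (C7–C11) and the ten-membered carbocycle (C8–C9) and removes C9–C11. C13, O8 and the side-chain ester follow.
Stereochemistry: Z-C4=C5 comes from neryl acetate and Z-C1=C10 from a Still–Gennari olefination. C6 comes from a catalytic asymmetric vinylzinc addition, and C7 is relayed from C6 through the bridged cyclobutane. C8 comes from a peripheral Rubottom oxidation steered by C7, and C2′/C3′ from a Sharpless epoxidation of angelyl alcohol.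

Key step: step 12

Remark: germacrane numbering is used throughout; C8 passes through the key step as CH2 and C11 as CH, because on the bridged cyclobutane an oxygen on C8 could only sit exo (trans to C6), which maps onto the 8-epimer of the target, a 2-silyloxyvinyl group next to the bis-allylic ester oxygen would be a labile vinylogous acylal, and an oxymethyl group on C11 of a β-keto ester would be lost by β-elimination.

**Step 1**
Reactants: 1 neryl acetate
Product: 2 (2Z)-3-methyl-6-oxohex-2-en-1-yl acetate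
Conditions: O3 (1 equiv), CH2Cl2, −78 °C; Me2S, −78 °C to rt
Reagents that add atoms: ozone, [O-][O+]=O
Why: Chemoselective ozonolysis: the terminal isopropylidene alkene is more electron-rich than the alkene that carries the allylic acetate, so one equivalent of ozone should cleave only the former and leave the Z alkene (later C4=C5) untouched.

**Step 2**
Reactants: 2 (2Z)-3-methyl-6-oxohex-2-en-1-yl acetate; 3 ethyl 2-[bis(2,2,2-trifluoroethoxy)phosphoryl]propanoate
Product: 4 ethyl (2Z,6Z)-8-acetoxy-2,6-dimethylocta-2,6-dienoate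
Conditions: KN(SiMe3)2, 18-crown-6, THF, −78 °C
Reagents that add atoms: none
Why: Still–Gennari olefination: the electron-poor bis(trifluoroethyl) phosphonate with a dissociated potassium base eliminates under kinetic control and should give the Z-2-methyl enoate, which fixes the Z geometry of C1=C10.

**Step 3**
Reactants: 4 ethyl (2Z,6Z)-8-acetoxy-2,6-dimethylocta-2,6-dienoate
Product: 5 ethyl (2Z,6Z)-8-hydroxy-2,6-dimethylocta-2,6-dienoate
Conditions: K2CO3 (0.2 equiv), EtOH, 0 °C to rt
Reagents that add atoms: none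
Why: Base-catalysed transesterification removes the unhindered primary acetate far faster than it touches the conjugated α-branched ethyl ester, and ethanol as solvent makes any exchange at that ester degenerate.

**Step 4**
Reactants: 5 ethyl (2Z,6Z)-8-hydroxy-2,6-dimethylocta-2,6-dienoate
Product: 6 ethyl (2Z,6Z)-2,6-dimethyl-8-oxoocta-2,6-dienoate
Conditions: TEMPO (10 mol %), PhI(OAc)2, MeCN/pH 7 buffer, 0 °C
Reagents that add atoms: none
Why: Oxoammonium (TEMPO) oxidation under buffered conditions is the standard way to turn nerol-type allylic alcohols into the Z-enals without Z/E isomerisation or over-oxidation.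

**Step 5**
Reactants: 6 ethyl (2Z,6Z)-2,6-dimethyl-8-oxoocta-2,6-dienoate
Product: 7 ethyl (2Z,6Z,8R)-8-hydroxy-2,6-dimethyldeca-2,6,9-trienoate
Conditions: Zn(CH=CH2)2 (salt-free, prepared beforehand from CH2=CHMgBr and ZnCl2), (+)-3-exo-morpholinoisoborneol [(+)-MIB, 10 mol %], toluene, −20 to 0 °C; aq NH4Cl
Reagents that add atoms: divinylzinc, C=C[Zn]C=C
Why: Amino-alcohol-catalysed asymmetric addition of an alkenylzinc reagent to an aldehyde: the (+)-ligand directs the vinyl group (C7=C8) to the Re face of the enal and so sets C6 in the configuration of the target (R at this stage), while the ester is inert to the organozinc.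

**Step 6**
Reactants: 7 ethyl (2Z,6Z,8R)-8-hydroxy-2,6-dimethyldeca-2,6,9-trienoate
Product: 8 ethyl (2Z,6Z,8R)-2,6-dimethyl-8-(triethylsilyloxy)deca-2,6,9-trienoate
Conditions: Et3SiCl, imidazole, CH2Cl2, 0 °C
Reagents that add atoms: chlorotriethylsilane, CC[Si](Cl)(CC)CC
Why: Silyl ether protection masks the C6 hydroxyl so that it cannot be acylated when the C9 acid is activated in step 8.

**Step 7**
Reactants: 8 ethyl (2Z,6Z,8R)-2,6-dimethyl-8-(triethylsilyloxy)deca-2,6,9-trienoate
Product: 9 (2Z,6Z,8R)-2,6-dimethyl-8-(triethylsilyloxy)deca-2,6,9-trienoic acid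
Conditions: LiOH, THF/EtOH/H2O, 40 °C; 1 M HCl to pH 4, 0 °C
Reagents that add atoms: lithium hydroxide, [Li+].[OH-]
Why: Saponification of the hindered conjugated ester proceeds by acyl–oxygen cleavage, which should leave the Z-C1=C10 geometry and the silyl ether intact under these mild conditions.

**Step 8**
Reactants: 9 (2Z,6Z,8R)-2,6-dimethyl-8-(triethylsilyloxy)deca-2,6,9-trienoic acid; 10 Meldrum's acid
Product: 11 5-[(2Z,6Z,8R)-1-hydroxy-2,6-dimethyl-8-(triethylsilyloxy)deca-2,6,9-trienylidene]-2,2-dimethyl-1,3-dioxane-4,6-dione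
Conditions: EDCI·HCl, DMAP, CH2Cl2, 0 °C to rt
Reagents that add atoms: none
Why: Carbodiimide/DMAP C-acylation of Meldrum's acid is the standard entry to acyl Meldrum's acids, which exist as stable hydrogen-bonded enols and here bring in C11 and C12.

**Step 9**
Reactants: 11 5-[(2Z,6Z,8R)-1-hydroxy-2,6-dimethyl-8-(triethylsilyloxy)deca-2,6,9-trienylidene]-2,2-dimethyl-1,3-dioxane-4,6-dione
Product: 12 5-[(2Z,6Z,8R)-1,8-dihydroxy-2,6-dimethyldeca-2,6,9-trienylidene]-2,2-dimethyl-1,3-dioxane-4,6-dione
Conditions: HF·pyridine, pyridine, THF, 0 °C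
Reagents that add atoms: none
Why: Fluoride-mediated desilylation buffered with pyridine frees the C6 alcohol without ionising the bis-allylic carbinol or opening the acyl Meldrum's acid.

**Step 10**
Reactants: 12 5-[(2Z,6Z,8R)-1,8-dihydroxy-2,6-dimethyldeca-2,6,9-trienylidene]-2,2-dimethyl-1,3-dioxane-4,6-dione
Product: 14 (5Z,9Z,11R)-11-ethenyl-5,9-dimethyl-1-oxacycloundeca-5,9-diene-2,4-dione, via acylketene 13 (not isolated)
Conditions: toluene (0.5 mM, syringe pump), 110 °C
Reagents that add atoms: none
Why: Acylketene macrolactonisation: thermolysis expels acetone and CO2, and at high dilution the very electrophilic acylketene is trapped by the C6 hydroxyl without any activating reagent, the two Z alkenes folding the chain for closure of the eleven-membered ring with retention at C6.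

**Step 11**
Reactants: 14 (5Z,9Z,11R)-11-ethenyl-5,9-dimethyl-1-oxacycloundeca-5,9-diene-2,4-dione
Product: 15 (3E,5Z,9Z,11R)-4-(tert-butyldimethylsilyloxy)-11-ethenyl-5,9-dimethyl-1-oxacycloundeca-3,5,9-trien-2-one
Conditions: TBSOTf, Et3N, CH2Cl2, −78 to 0 °C
Reagents that add atoms: tert-butyldimethylsilyl triflate, CC(C)(C)[Si](C)(C)OS(=O)(=O)C(F)(F)F
Why: Soft enolisation (silyl triflate/amine) O-silylates the β-keto ester, and the isomer with C10 and C12 cis on C9=C11 is expected because a trans alkene next to two Z alkenes would strain the eleven-membered ring.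

**Step 12**
Reactants: 15 (3E,5Z,9Z,11R)-4-(tert-butyldimethylsilyloxy)-11-ethenyl-5,9-dimethyl-1-oxacycloundeca-3,5,9-trien-2-one
Product: 18 (1(10)Z,4Z,6R,7S)-9-oxogermacra-1(10),4-dien-12,6-olide, via cyclobutane silyl ether 16 (not isolated), via cyclobutanol 17 (not isolated)
Conditions: [Ir(dF(CF3)ppy)2(dtbbpy)]PF6 (2 mol %), degassed CH2Cl2 (2 mM), 450 nm LED, 0 °C; then Bu4NF, THF, 0 °C; aq NH4Cl
Reagents that add atoms: none
Why: Proposed new method: energy transfer from the excited iridium complex populates the triplet of the 3-silyloxy-2,4-dienoate C12(=O)–C11=C9–C10=C1, its terminus C11 bonds to C7 of the vinyl group, the 1,4-diradical (silyloxyallyl radical at C9, primary radical at C8) closes C8–C9 after intersystem crossing to give cyclobutane 16, and fluoride then unmasks the C9 alkoxide of 17, whose strain-driven retro-aldol cleavage of C9–C11 gives 18. The closest known reaction types are the De Mayo reaction run on O-protected enols, the visible-light-sensitised intramolecular [2+2] cycloaddition of 1,3-dienes with tethered alkenes and the fluoride-induced opening of 2-silyloxycyclobutanecarboxylates; what has no precedent is an ester as the three-atom tether inside an eleven-membered ring. The γ-lactone (C7–C11–C12–O–C6) closes 5-exo at the internal vinyl carbon, as the rule of five demands for a 1,6-diene, and the ten-membered carbocycle (C1 to C10) closes in the radical recombination C8–C9 that completes the four-membered ring and becomes a simple ring once C9–C11 is cut. C7 is the only new stereocentre that survives (C9 of 16 becomes trigonal and C11 becomes CH2) and it is controlled by C6: the six-atom chain C5–C4–C3–C2–C1–C10 can link C6 and C9 only on one face of the new lactone and the cyclobutane must be cis-fused, so C5, C8 and C9 lie on the same face and H6 and H7 are cis, while a diradical formed on the other vinyl face cannot close and reverts to 15. The step needs the s-cis ester rotamer, which the three cis units C4=C5, C1=C10 and C9=C11 of the ring should make competitive with the usual s-trans form, and it needs C1=C10 and C4=C5 to stay Z, which is helped because 16 has no chromophore left that the sensitiser can excite and because a crossed addition to C4=C5 would have to join two fully substituted carbons. The silyl lock keeps the enone tautomer out of the photochemistry and delays the retro-aldol until the light is off, so that the Z-enone of 18 is never irradiated.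

**Step 13**
Reactants: 18 (1(10)Z,4Z,6R,7S)-9-oxogermacra-1(10),4-dien-12,6-olide
Product: 19 (1(10)Z,4Z,6R,7R,8E)-9-(tert-butyldimethylsilyloxy)germacra-1(10),4,8-trien-12,6-olide
Conditions: TBSOTf, Et3N, CH2Cl2, −78 to 0 °C
Reagents that add atoms: tert-butyldimethylsilyl triflate, CC(C)(C)[Si](C)(C)OS(=O)(=O)C(F)(F)F
Why: Soft enolisation: C8 is the only α-CH2 of the ketone and the lactone is not enolised by silyl triflate/amine at low temperature, so the cross-conjugated silyl dienol ether should form, which masks the ketone for step 14 and prepares C8 for oxidation.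

**Step 14**
Reactants: 19 (1(10)Z,4Z,6R,7R,8E)-9-(tert-butyldimethylsilyloxy)germacra-1(10),4,8-trien-12,6-olide
Product: 20 (1(10)Z,4Z,6R,7S,8E,11R)-9-(tert-butyldimethylsilyloxy)-13-(dimethylamino)germacra-1(10),4,8-trien-12,6-olide
Conditions: LiN(iPr)2, THF, −78 °C; Me2N=CH2 I (1.05 equiv), −78 to 0 °C
Reagents that add atoms: Eschenmoser's salt, C=[N+](C)C.[I-]
Why: Mannich reaction of a lactone lithium enolate with Eschenmoser's salt: with the ketone masked, C11–H2 is the only acidic site, and the iminium ion should enter from the convex face (cis to H7), a configuration that is erased in step 15.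

**Step 15**
Reactants: 20 (1(10)Z,4Z,6R,7S,8E,11R)-9-(tert-butyldimethylsilyloxy)-13-(dimethylamino)germacra-1(10),4,8-trien-12,6-olide
Product: 22 (1(10)Z,4Z,6S,7S,8E)-9-(tert-butyldimethylsilyloxy)germacra-1(10),4,8,11(13)-tetraen-12,6-olide, via trimethylammonium iodide 21 (not isolated)
Conditions: MeI, CH2Cl2, rt; then aq NaHCO3, rt
Reagents that add atoms: iodomethane, CI (its carbon is carried by 21 and leaves with the amine)
Why: Exhaustive methylation and Hofmann-type E1cB elimination of the β-ammonio lactone is the classical second half of the α-methylenation of lactones and needs only bicarbonate, which the silyl dienol ether tolerates.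

**Step 16**
Reactants: 22 (1(10)Z,4Z,6S,7S,8E)-9-(tert-butyldimethylsilyloxy)germacra-1(10),4,8,11(13)-tetraen-12,6-olide
Product: 24 (1(10)Z,4Z,6S,7R,8R)-8-hydroxy-9-oxogermacra-1(10),4,11(13)-trien-12,6-olide, via silyloxy epoxide 23 (not isolated)
Conditions: dimethyldioxirane (1.0 equiv), acetone/CH2Cl2, −78 °C; then HF·pyridine, THF, 0 °C
Reagents that add atoms: dimethyldioxirane, CC1(C)OO1
Why: Rubottom oxidation: the silyl enol ether is by far the most electron-rich alkene, allylic 1,3-strain places H7 in the plane of C8=C9 so that the ring chain through C6 shields the inner face, and attack of the dioxirane from the outer face (the side of C11) should give the 8R carbinol after fluoride opens the silyloxy epoxide.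

**Step 17**
Reactants: 25 angelic acid
Product: 26 (2Z)-2-methylbut-2-en-1-ol
Conditions: LiAlH4, Et2O, 0 °C to rt
Reagents that add atoms: none
Why: Hydride reduction of the α,β-unsaturated acid takes place at the carboxyl group only and keeps the Z alkene.

**Step 18**
Reactants: 26 (2Z)-2-methylbut-2-en-1-ol
Product: 27 [(2R,3S)-2,3-dimethyloxiran-2-yl]methanol
Conditions: Ti(OiPr)4 (10 mol %), D-(−)-diisopropyl tartrate (12 mol %), t-BuOOH, 4 Å MS, CH2Cl2, −20 °C
Reagents that add atoms: tert-butyl hydroperoxide, CC(C)(C)OO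
Why: Sharpless asymmetric epoxidation: the D-(−)-tartrate delivers oxygen to the face that gives the (2R,3S)-epoxy alcohol, and the syn addition keeps the C3′ methyl cis to the CH2OH group.

**Step 19**
Reactants: 27 [(2R,3S)-2,3-dimethyloxiran-2-yl]methanol
Product: 28 (2S,3S)-2,3-dimethyloxirane-2-carboxylic acid
Conditions: RuCl3 (2 mol %), NaIO4, MeCN/EtOAc/H2O, 0 °C to rt
Reagents that add atoms: sodium periodate, [Na+].[O-]I(=O)(=O)=O
Why: RuO4-catalysed oxidation takes primary epoxy alcohols to glycidic acids without touching the epoxide, so both stereocentres are kept (C2′ changes its descriptor to S only through the change in priorities).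

**Step 20**
Reactants: 24 (1(10)Z,4Z,6S,7R,8R)-8-hydroxy-9-oxogermacra-1(10),4,11(13)-trien-12,6-olide; 28 (2S,3S)-2,3-dimethyloxirane-2-carboxylic acid
Product: 29 (1(10)Z,4Z,6S,7S,8R)-8-[(2S,3S)-2,3-epoxy-2-methylbutanoyloxy]-9-oxogermacra-1(10),4,11(13)-trien-12,6-olide (CNP0183761.1)
Conditions: 2-methyl-6-nitrobenzoic anhydride, DMAP, Et3N, CH2Cl2, rt
Reagents that add atoms: none
Why: Shiina esterification (mixed anhydride, DMAP as acyl-transfer catalyst) joins hindered partners at room temperature by acyl–oxygen bond formation, so C8, C2′ and C3′ keep their configuration and the conditions are too mild to epimerise the α-acyloxy ketone.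

**Compound list**
1 | neryl acetate | CC(=O)OC/C=C(/C)CCC=C(C)C | starting material
2 | (2Z)-3-methyl-6-oxohex-2-en-1-yl acetate | CC(=O)OC/C=C(/C)CCC=O | intermediate
3 | ethyl 2-[bis(2,2,2-trifluoroethoxy)phosphoryl]propanoate | CCOC(=O)C(C)P(=O)(OCC(F)(F)F)OCC(F)(F)F | starting material
4 | ethyl (2Z,6Z)-8-acetoxy-2,6-dimethylocta-2,6-dienoate | CC(=O)OC/C=C(/C)CC/C=C(/C)C(=O)OCC | intermediate
5 | ethyl (2Z,6Z)-8-hydroxy-2,6-dimethylocta-2,6-dienoate | OC/C=C(/C)CC/C=C(/C)C(=O)OCC | intermediate
6 | ethyl (2Z,6Z)-2,6-dimethyl-8-oxoocta-2,6-dienoate | O=C/C=C(/C)CC/C=C(/C)C(=O)OCC | intermediate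
7 | ethyl (2Z,6Z,8R)-8-hydroxy-2,6-dimethyldeca-2,6,9-trienoate | O[C@H](C=C)/C=C(/C)CC/C=C(/C)C(=O)OCC | intermediate
8 | ethyl (2Z,6Z,8R)-2,6-dimethyl-8-(triethylsilyloxy)deca-2,6,9-trienoate | CC[Si](CC)(CC)O[C@H](C=C)/C=C(/C)CC/C=C(/C)C(=O)OCC | intermediate
9 | (2Z,6Z,8R)-2,6-dimethyl-8-(triethylsilyloxy)deca-2,6,9-trienoic acid | CC[Si](CC)(CC)O[C@H](C=C)/C=C(/C)CC/C=C(/C)C(=O)O | intermediate
10 | Meldrum's acid | CC1(C)OC(=O)CC(=O)O1 | starting material
11 | acyl Meldrum's acid (enol), O6-triethylsilyl | CC[Si](CC)(CC)O[C@H](C=C)/C=C(/C)CC/C=C(/C)C(O)=C1C(=O)OC(C)(C)OC1=O | intermediate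
12 | acyl Meldrum's acid (enol), free C6 hydroxyl | O[C@H](C=C)/C=C(/C)CC/C=C(/C)C(O)=C1C(=O)OC(C)(C)OC1=O | intermediate
13 | acylketene, (4Z,8Z,10R)-10-hydroxy-4,8-dimethyldodeca-1,4,8,11-tetraene-1,3-dione | O[C@H](C=C)/C=C(/C)CC/C=C(/C)C(=O)C=C=O | intermediate
14 | (5Z,9Z,11R)-11-ethenyl-5,9-dimethyl-1-oxacycloundeca-5,9-diene-2,4-dione | O=C1CC(=O)O[C@H](C=C)/C=C(/C)CC/C=C1/C | intermediate
15 | (3E,5Z,9Z,11R)-4-(tert-butyldimethylsilyloxy)-11-ethenyl-5,9-dimethyl-1-oxacycloundeca-3,5,9-trien-2-one | C1/C(C)=C\[C@@H](C=C)OC(=O)/C=C(/O[Si](C)(C)C(C)(C)C)C(/C)=C\C1 | intermediate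
16 | (6R,7S,9S,11S) photoadduct: cyclobutane C7–C8–C9–C11 cis-fused to the γ-lactone, OTBS on C9 exo, chain C10 to C5 bridging C9 and C6 on the endo face | O=C1O[C@H]2/C=C(/C)CC/C=C(/C)[C@]3(O[Si](C)(C)C(C)(C)C)C[C@H]2[C@H]13 | intermediate
17 | (6R,7S,9S,11S) cyclobutanol from 16 (reacts as its alkoxide) | O=C1O[C@H]2/C=C(/C)CC/C=C(/C)[C@]3(O)C[C@H]2[C@H]13 | intermediate
18 | (1(10)Z,4Z,6R,7S)-9-oxogermacra-1(10),4-dien-12,6-olide (cis-fused lactone) | C1C(=O)O[C@H]2/C=C(/C)CC/C=C(/C)C(=O)C[C@@H]12 | intermediate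
19 | (1(10)Z,4Z,6R,7R,8E)-9-(tert-butyldimethylsilyloxy)germacra-1(10),4,8-trien-12,6-olide | C1C(=O)O[C@H]2/C=C(/C)CC/C=C(/C)C(/O[Si](C)(C)C(C)(C)C)=C\[C@@H]12 | intermediate
20 | (11R)-13-dimethylamino derivative of 19 | CN(C)C[C@@H]1C(=O)O[C@H]2/C=C(/C)CC/C=C(/C)C(/O[Si](C)(C)C(C)(C)C)=C\[C@@H]12 | intermediate
21 | 13-trimethylammonium iodide from 20 | C[N+](C)(C)C[C@@H]1C(=O)O[C@H]2/C=C(/C)CC/C=C(/C)C(/O[Si](C)(C)C(C)(C)C)=C\[C@@H]12.[I-] | intermediate
22 | (1(10)Z,4Z,6S,7S,8E)-9-(tert-butyldimethylsilyloxy)germacra-1(10),4,8,11(13)-tetraen-12,6-olide | C=C1C(=O)O[C@H]2/C=C(/C)CC/C=C(/C)C(/O[Si](C)(C)C(C)(C)C)=C\[C@@H]12 | intermediate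
23 | (8R,9R)-8,9-epoxide of 22 (silyloxy epoxide) | C=C1C(=O)O[C@H]2/C=C(/C)CC/C=C(/C)[C@]3(O[Si](C)(C)C(C)(C)C)O[C@@H]3[C@@H]12 | intermediate
24 | (1(10)Z,4Z,6S,7R,8R)-8-hydroxy-9-oxogermacra-1(10),4,11(13)-trien-12,6-olide | C=C1C(=O)O[C@H]2/C=C(/C)CC/C=C(/C)C(=O)[C@H](O)[C@@H]12 | intermediate
25 | angelic acid | C/C=C(/C)C(O)=O | starting material
26 | (2Z)-2-methylbut-2-en-1-ol | C/C=C(/C)CO | intermediate
27 | [(2R,3S)-2,3-dimethyloxiran-2-yl]methanol | OC[C@@]1(C)O[C@H]1C | intermediate
28 | (2S,3S)-2,3-dimethyloxirane-2-carboxylic acid | OC(=O)[C@@]1(C)O[C@H]1C | intermediate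
29 | CNP0183761.1 | C=C1C(=O)O[C@H]2/C=C(/C)CC/C=C(/C)C(=O)[C@H](OC(=O)[C@@]3(C)O[C@H]3C)[C@@H]12 | target

Total steps: 20. Longest linear sequence: 17 (steps 1 to 16 and step 20).

**Steps most likely to fail**

**1. Step 12 (bears the label "Proposed new method:").**
- What may go wrong: the triplet may decay by twisting about C9=C11 or C1=C10 (Z/E leakage) faster than C11 bonds to C7, because the lactone stays in the s-trans ester rotamer. The diradical may also recombine at C1 instead of C9.
- Fallback, known chemistry only, from 6 back to 18. Ground-state additions to C7 place C8 trans to C5, so the C6 epimer is carried and C6 is inverted at the end.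
- Enal 6 is vinylated as in step 5 but with (−)-MIB to give ethyl (2Z,6Z,8S)-8-hydroxy-2,6-dimethyldeca-2,6,9-trienoate F1, which is silylated to its triethylsilyl ether F2. MeNH(OMe)·HCl/iPrMgCl gives the Weinreb amide F3, and CH2=CHMgBr gives the cross-conjugated vinyl ketone F4.
- Ring-closing metathesis (second-generation Grubbs catalyst, high dilution) joins C7 and C8 to the ten-membered trienone silyl ether F5, and HF·pyridine frees the γ-hydroxy enone F6. Heating with Meldrum's acid 10 gives the hydrogen malonate F7. DBU then triggers a tethered 5-exo Michael addition of C11 to C7 that, with H6 eclipsing the Z alkene, should give the trans-fused α-carboxy lactone F8.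
- Thermal decarboxylation leads to the 6-epimer of 18 F9, and LiOH opens it to the hydroxy acid F10. Mitsunobu lactonisation (PPh3, DIAD) closes the lactone with inversion at C6 to give 18.

**2. Step 10.**
- What may go wrong: dimerisation and oligomerisation of the acylketene may outrun closure of the strained eleven-membered ring.
- Fallback, from 7 back to 14. The ring is closed at C9–C11 instead of C12–O.
- iBu2AlH reduces the ester of 7 to (2Z,6Z,8R)-2,6-dimethyldeca-2,6,9-triene-1,8-diol F11. TEMPO/PhI(OAc)2 oxidises only the primary allylic alcohol to the hydroxy enal F12, and bromoacetyl bromide/pyridine gives the bromoacetate F13.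
- SmI2 (THF, high dilution) effects an intramolecular Reformatsky reaction to the eleven-membered β-hydroxy lactone F14 (epimers at C9). Dess–Martin periodinane then gives 14.

**3. Step 16.**
- What may go wrong: facial selectivity at C8=C9 may be poor, or C4=C5 may be epoxidised in competition.
- Fallback, from 22 to 29. If the oxidant enters from the inner face, the same two operations give the (8S)-alcohol F15.
- Instead of an acyl-transfer esterification, F15 is coupled with acid 28 under Mitsunobu conditions (PPh3, DIAD, toluene, 0 °C). This is an SN2 displacement next to the ketone that inverts C8 and gives 29 directly.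

**Further compounds**
F1 | step 12 | ethyl (2Z,6Z,8S)-8-hydroxy-2,6-dimethyldeca-2,6,9-trienoate | O[C@@H](C=C)/C=C(/C)CC/C=C(/C)C(=O)OCC
F2 | step 12 | ethyl (2Z,6Z,8S)-2,6-dimethyl-8-(triethylsilyloxy)deca-2,6,9-trienoate | CC[Si](CC)(CC)O[C@@H](C=C)/C=C(/C)CC/C=C(/C)C(=O)OCC
F3 | step 12 | (2Z,6Z,8S)-N-methoxy-N,2,6-trimethyl-8-(triethylsilyloxy)deca-2,6,9-trienamide | CC[Si](CC)(CC)O[C@@H](C=C)/C=C(/C)CC/C=C(/C)C(=O)N(C)OC
F4 | step 12 | (4Z,8Z,10S)-4,8-dimethyl-10-(triethylsilyloxy)dodeca-1,4,8,11-tetraen-3-one | CC[Si](CC)(CC)O[C@@H](C=C)/C=C(/C)CC/C=C(/C)C(=O)C=C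
F5 | step 12 | (2Z,6Z,8S,9Z)-2,6-dimethyl-8-(triethylsilyloxy)cyclodeca-2,6,9-trien-1-one | C1/C(C)=C\[C@@H](O[Si](CC)(CC)CC)/C=C\C(=O)C(/C)=C\C1
F6 | step 12 | (2Z,6Z,8S,9Z)-8-hydroxy-2,6-dimethylcyclodeca-2,6,9-trien-1-one | C1/C(C)=C\[C@@H](O)/C=C\C(=O)C(/C)=C\C1
F7 | step 12 | hydrogen malonate of F6 | C1/C(C)=C\[C@@H](OC(=O)CC(=O)O)/C=C\C(=O)C(/C)=C\C1
F8 | step 12 | trans-fused (6S,7S)-11-carboxy-9-oxogermacra-1(10),4-dien-12,6-olide | OC(=O)C1C(=O)O[C@@H]2/C=C(/C)CC/C=C(/C)C(=O)C[C@@H]12
F9 | step 12 | (1(10)Z,4Z,6S,7S)-9-oxogermacra-1(10),4-dien-12,6-olide (6-epimer of 18) | C1C(=O)O[C@@H]2/C=C(/C)CC/C=C(/C)C(=O)C[C@@H]12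
F10 | step 12 | (1(10)Z,4Z,6S,7S)-6-hydroxy-9-oxogermacra-1(10),4-dien-12-oic acid | OC(=O)C[C@@H]1CC(=O)C(/C)=C\CC/C(C)=C\[C@H]1O
F11 | step 10 | (2Z,6Z,8R)-2,6-dimethyldeca-2,6,9-triene-1,8-diol | O[C@H](C=C)/C=C(/C)CC/C=C(/C)CO
F12 | step 10 | (2Z,6Z,8R)-8-hydroxy-2,6-dimethyldeca-2,6,9-trienal | O[C@H](C=C)/C=C(/C)CC/C=C(/C)C=O
F13 | step 10 | (3R,4Z,8Z)-5,9-dimethyl-10-oxodeca-1,4,8-trien-3-yl bromoacetate | BrCC(=O)O[C@H](C=C)/C=C(/C)CC/C=C(/C)C=O
F14 | step 10 | (5Z,9Z,11R)-11-ethenyl-4-hydroxy-5,9-dimethyl-1-oxacycloundeca-5,9-dien-2-one | OC1CC(=O)O[C@H](C=C)/C=C(/C)CC/C=C1/C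
F15 | step 16 | (1(10)Z,4Z,6S,7R,8S)-8-hydroxy-9-oxogermacra-1(10),4,11(13)-trien-12,6-olide | C=C1C(=O)O[C@H]2/C=C(/C)CC/C=C(/C)C(=O)[C@@H](O)[C@@H]12
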